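**Retrosynthetic overview**

1. Ring letters: A = cyclopentane carrying CO2Me, B = cyclohexenone, C = carbocycle of the 3-azabicyclo[3.3.1]nonane, D = δ-lactam, E = nine-membered N-bridge. The last operations are functional-group changes: aldehyde-to-ester oxidation, hydrogenation of a ring-A enoate (sets the ester carbon) and desilylation.
2. Key disconnection: rings A and C are opened together by cutting (i) the bond from the bridgehead quaternary carbon (the α-carbon of the ring-D lactam) to the β-carbon of the ring-B enone and (ii) the ring-A bond from the CH2 next to that quaternary carbon to the ester-bearing CH. This leaves a D/E bicyclic α-formyl lactam, linked through one CH2 to a 3-chlorocyclohexenone that carries a CH2CHO arm.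
3. Enabling feature: the quaternary carbon shared by rings A, C and D and its ring-A CH2 neighbour are the α- and β-atoms of the lactam carbonyl. As an α-formyl lactam they react first as a soft carbon nucleophile and then as a non-enolisable aldehyde. Ring B supplies the matching pair: its enone β-carbon (as vinylogous acyl chloride) and the carbon α to the future ester (as enolisable aldehyde).
4. Fragments: the lactam part comes from (S)-paraconic acid (double lactone alkylation for the quaternary carbon, syn-aldol for the hydroxy/methyl pair, Fukuyama–Mitsunobu closure of ring E, transannular lactone aminolysis for ring D). Ring B comes from 3-ethoxycyclohexenone by decarboxylative asymmetric allylation. The two are joined by Negishi coupling.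
5. Order of ring formation: E, then D, then ring B attached, then C and A together in the key step.

Key step: step 26

Remark: (S)-paraconic acid is taken as a catalogue compound. Compounds 23 to 27 and 34 to 36 are carried as mixtures of epimers at the acetal-bearing lactam α-carbon, which becomes planar in step 25. In step 20 the ligand enantiomer is the one that delivers the (R)-ketone; the sense of induction is assumed by analogy with simple α-allyl cyclohexanones, and the antipodal ligand is used if it proves opposite. Steps 19 to 22 are the convergent branch to the ring-B fragment.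

**Route**

Step 1
Reactants: 1 (S)-paraconic acid
Product: 2 (R)-4-(hydroxymethyl)dihydrofuran-2(3H)-one
Conditions: BH3·SMe2, THF, 0 to 23 °C; MeOH quench
Reagents that add atoms: none
Why: Borane reduces the free carboxylic acid much faster than the lactone (chemoselective acyloxyborane reduction), and the existing stereocenter is not touched.

Step 2
Reactants: 2 (R)-4-(hydroxymethyl)dihydrofuran-2(3H)-one
Product: 3 (R)-4-(benzyloxymethyl)dihydrofuran-2(3H)-one
Conditions: benzyl 2,2,2-trichloroacetimidate, TfOH (5 mol%), CH2Cl2/cyclohexane, 0 °C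
Reagents that add atoms: benzyl 2,2,2-trichloroacetimidate ClC(Cl)(Cl)C(=N)OCc1ccccc1
Why: Acid-catalysed imidate benzylation avoids alkoxide conditions, under which the lactone would transpose onto the other CH2O arm and racemise 2.

Step 3
Reactants: 3 (R)-4-(benzyloxymethyl)dihydrofuran-2(3H)-one; 4 allyl bromide
Product: 5 (3S,4R)-3-allyl-4-(benzyloxymethyl)dihydrofuran-2(3H)-one
Conditions: LiN(iPr)2, THF, −78 °C; then 4, −78 to −40 °C
Reagents that add atoms: none
Why: Lactone enolate alkylation should occur anti to the 4-substituent (trans product); this center is re-enolised in step 4.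

Step 4
Reactants: 5 (3S,4R)-3-allyl-4-(benzyloxymethyl)dihydrofuran-2(3H)-one; 6 tert-butyl bromoacetate
Product: 7 tert-butyl 2-[(3S,4R)-3-allyl-4-(benzyloxymethyl)-2-oxotetrahydrofuran-3-yl]acetate
Conditions: LiN(iPr)2, THF/DMPU, −78 °C; then 6, −78 to −30 °C
Reagents that add atoms: none
Why: In this second enolate alkylation the electrophile should again enter anti to the benzyloxymethyl group, which fixes the quaternary center with the acetate arm trans and the allyl arm cis to that group.

Step 5
Reactants: 7 tert-butyl 2-[(3S,4R)-3-allyl-4-(benzyloxymethyl)-2-oxotetrahydrofuran-3-yl]acetate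
Product: 9 tert-butyl 2-[(3S,4R)-4-(benzyloxymethyl)-3-(3-hydroxypropyl)-2-oxotetrahydrofuran-3-yl]acetate, via B-alkyl-9-BBN adduct 8 (not isolated)
Conditions: 9-BBN, THF, 0 to 23 °C; then 30% H2O2, aq. NaOAc, 0 °C
Reagents that add atoms: hydrogen peroxide OO
Why: Anti-Markovnikov hydroboration–oxidation of the terminal alkene; 9-BBN and buffered peroxide leave the lactone and the tert-butyl ester intact.

Step 6
Reactants: 9 tert-butyl 2-[(3S,4R)-4-(benzyloxymethyl)-3-(3-hydroxypropyl)-2-oxotetrahydrofuran-3-yl]acetate
Product: 10 tert-butyl 2-[(3S,4R)-4-(benzyloxymethyl)-2-oxo-3-(3-oxopropyl)tetrahydrofuran-3-yl]acetate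
Conditions: Dess–Martin periodinane, NaHCO3, CH2Cl2, 0 to 23 °C
Reagents that add atoms: none
Why: Dess–Martin oxidation takes the primary alcohol to the aldehyde under neutral conditions without touching the esters.

Step 7
Reactants: 10 tert-butyl 2-[(3S,4R)-4-(benzyloxymethyl)-2-oxo-3-(3-oxopropyl)tetrahydrofuran-3-yl]acetate; 11 (S)-4-benzyl-3-propionyloxazolidin-2-one
Product: 12 syn-aldol adduct (new unit 2S,3R: acyl oxazolidinone, α-methyl, β-hydroxy; the carbinol carbon is the former aldehyde carbon and is joined to the lactone α-carbon through two CH2 groups)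
Conditions: 11, Bu2BOTf, iPr2NEt, CH2Cl2, 0 °C; then 10, −78 to 0 °C; pH 7 buffer/MeOH/H2O2 work-up
Reagents that add atoms: none
Why: Evans syn-aldol reaction, in which the Z-boron enolate and the (S)-benzyl auxiliary set the carbinol and methyl centers (syn, reagent control) independently of the remote lactone centers.

Step 8
Reactants: 12 syn-aldol adduct
Product: 13 TBS ether of the aldol adduct
Conditions: TBSOTf, 2,6-lutidine, CH2Cl2, −78 °C
Reagents that add atoms: tert-butyldimethylsilyl triflate CC(C)(C)[Si](C)(C)OS(=O)(=O)C(F)(F)F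
Why: Silylation of the secondary alcohol blocks retro-aldol cleavage and masks this hydroxyl for the two Mitsunobu steps.

Step 9
Reactants: 13 TBS ether of the aldol adduct
Product: 14 primary alcohol (auxiliary removed; chain CH2OH–CH(CH3)–CH(OTBS)–(CH2)2– on the lactone α-carbon)
Conditions: NaBH4, THF/H2O (4:1), 0 to 23 °C
Reagents that add atoms: none
Why: Borohydride cleaves the activated imide reductively to the primary alcohol, while the α-quaternary lactone and the tert-butyl ester are too hindered to react.

Step 10
Reactants: 14 primary alcohol; 15 2-nitrobenzenesulfonamide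
Product: 16 N-alkyl 2-nitrobenzenesulfonamide
Conditions: 15 (3 equiv), PPh3, DIAD, THF/PhMe, 0 to 23 °C
Reagents that add atoms: none
Why: Mitsunobu N-alkylation of the acidic sulfonamide (Fukuyama amine synthesis) at the only free, unhindered primary carbinol.

Step 11
Reactants: 16 N-alkyl 2-nitrobenzenesulfonamide
Product: 18 4,4-disubstituted γ-lactone carrying a free CH2OH arm (lactone now between the neopentyl CH2O and the former tert-butyl ester), via diol 17 (not isolated)
Conditions: LiBH4, THF, 0 to 23 °C; then CSA (0.2 equiv), PhMe, 60 °C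
Reagents that add atoms: none
Why: LiBH4 reduces the lactone but not the tert-butyl ester, and acid then closes the five-membered lactone from the neopentyl hydroxyl (γ- preferred over δ-lactone), which frees the other CH2OH arm and so differentiates the two primary alcohols.

Step 12
Reactants: 18 γ-lactone alcohol
Product: 19 N-Ns nine-membered cyclic amine (ring E) with the γ-lactone spiro-fused at the quaternary carbon
Conditions: PPh3, DIAD, PhMe/THF (0.003 M, slow addition), 23 to 60 °C
Reagents that add atoms: none
Why: Intramolecular Fukuyama–Mitsunobu alkylation of the Ns-amide under high dilution is an established way to nine-membered cyclic amines, and no other free hydroxyl is present.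

Step 13
Reactants: 19 N-Ns nine-membered cyclic amine
Product: 21 bicyclic bridgehead lactam (rings D/E) with free neopentyl CH2OH, via secondary amine 20 (not isolated)
Conditions: PhSH, K2CO3, DMF, 23 °C; then 2-hydroxypyridine (0.2 equiv), PhMe, 100 °C
Reagents that add atoms: none
Why: Thiolate removes the Ns group by nucleophilic aromatic substitution, and the freed ring amine, held across the ring from the lactone carbonyl, opens it transannularly to the six-membered lactam and releases the CH2OH group.

Step 14
Reactants: 21 bicyclic lactam alcohol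
Product: 22 triethylsilyl ether
Conditions: Et3SiCl, imidazole, CH2Cl2, 0 °C
Reagents that add atoms: chlorotriethylsilane CC[Si](Cl)(CC)CC
Why: Silylation of the primary alcohol protects it from the strong base of step 15.

Step 15
Reactants: 22 triethylsilyl ether
Product: 23 α-(dimethoxymethyl) lactam
Conditions: LiN(iPr)2, THF, −78 °C; then HC(OMe)3/BF3·OEt2 (premixed at −30 °C in CH2Cl2), −78 to −20 °C
Reagents that add atoms: trimethyl orthoformate COC(OC)OC
Why: The lactam lithium enolate is alkylated by the dimethoxycarbenium ion (Mukaiyama-type orthoester alkylation), which installs the formyl carbon as its acetal; the new α-center later becomes planar, so its configuration does not matter.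

Step 16
Reactants: 23 α-(dimethoxymethyl) lactam
Product: 25 neopentyl acetate, via primary alcohol 24 (not isolated)
Conditions: Bu4NF, AcOH, THF, 0 °C; then Ac2O, Et3N, DMAP, 23 °C
Reagents that add atoms: acetic anhydride CC(=O)OC(C)=O
Why: Buffered fluoride should remove the primary triethylsilyl ether selectively beside the secondary TBS ether, and acetylation puts the target's acetate in place now that no strong-base step follows.

Step 17
Reactants: 25 neopentyl acetate
Product: 26 primary alcohol (benzyl ether cleaved)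
Conditions: H2 (1 atm), Pd(OH)2/C, EtOAc, 23 °C
Reagents that add atoms: none
Why: Hydrogenolysis removes the benzyl ether; acetal, acetate, lactam and silyl ether are inert.

Step 18
Reactants: 26 primary alcohol
Product: 27 primary iodide
Conditions: I2, PPh3, imidazole, PhMe/MeCN, 23 to 50 °C
Reagents that add atoms: iodine II
Why: Appel-type iodination (SN2 on the alkoxyphosphonium ion) converts the β-branched primary alcohol into the iodide needed for zinc insertion.

Step 19
Reactants: 28 3-ethoxycyclohex-2-en-1-one; 29 allyl chloroformate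
Product: 30 allyl (5-ethoxycyclohexa-1,5-dien-1-yl) carbonate
Conditions: LiN(SiMe3)2, TMEDA, THF, −78 °C; then 29
Reagents that add atoms: none
Why: Kinetic deprotonation at the α′-carbon of the vinylogous ester and O-acylation (favoured by TMEDA) give the enol carbonate needed for decarboxylative allylation.

Step 20
Reactants: 30 allyl (5-ethoxycyclohexa-1,5-dien-1-yl) carbonate
Product: 31 (R)-6-allyl-3-ethoxycyclohex-2-en-1-one
Conditions: Pd2(dba)3·CHCl3 (2.5 mol%), (R,R)-N,N′-(9,10-dihydro-9,10-ethanoanthracene-11,12-diyl)bis[2-(diphenylphosphino)benzamide] (5.5 mol%), PhMe, 23 °C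
Reagents that add atoms: none
Why: Palladium-catalysed decarboxylative asymmetric allylic alkylation of the enol carbonate, in which the chiral diphosphine controls the enolate face and sets the tertiary α′-stereocenter.

Step 21
Reactants: 31 (R)-6-allyl-3-ethoxycyclohex-2-en-1-one
Product: 32 (R)-6-allyl-3-ethoxy-2-iodocyclohex-2-en-1-one
Conditions: N-iodosuccinimide, CH2Cl2, 0 °C, dark
Reagents that add atoms: N-iodosuccinimide O=C1CCC(=O)N1I
Why: Electrophilic iodination goes to the nucleophilic α-carbon of the vinylogous ester (enol ether β-carbon), which is far more electron-rich than the terminal alkene.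

Step 22
Reactants: 32 (R)-6-allyl-3-ethoxy-2-iodocyclohex-2-en-1-one
Product: 33 (R)-4-allyl-3-chloro-2-iodocyclohex-2-en-1-one
Conditions: (COCl)2, DMF (cat.), CH2Cl2, 0 to 23 °C
Reagents that add atoms: oxalyl chloride O=C(Cl)C(Cl)=O
Why: Oxalyl chloride acylates the only basic oxygen (the ketone of the vinylogous ester), chloride adds at that carbon and ethyl chloride is lost from the resulting oxocarbenium ion, so chlorine should end on the former carbonyl carbon next to the allyl-bearing center (Vilsmeier-type 1,3-transposition), an outcome a free 1,3-dione would not give selectively.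

Step 23
Reactants: 27 primary iodide; 33 (R)-4-allyl-3-chloro-2-iodocyclohex-2-en-1-one
Product: 35 coupled lactam–chloroenone, via alkylzinc iodide 34 (not isolated)
Conditions: Zn dust (activated with Me3SiCl and BrCH2CH2Br), LiCl, THF, 45 °C; then 33, PdCl2(dppf)·CH2Cl2 (5 mol%), THF/DMA, 23 to 40 °C
Reagents that add atoms: none
Why: Zinc insertion into the primary iodide and Negishi coupling with the α-iodoenone join the fragments, since oxidative addition is much faster at the C–I bond than at the vinylogous acyl chloride.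

Step 24
Reactants: 35 coupled lactam–chloroenone
Product: 36 aldehyde (allyl group cleaved to CH2CHO)
Conditions: OsO4 (2 mol%), NaIO4, 2,6-lutidine, dioxane/H2O (3:1), 23 °C
Reagents that add atoms: osmium tetroxide O=[Os](=O)(=O)=O; sodium periodate [Na+].[O-]I(=O)(=O)=O
Why: Lemieux–Johnson cleavage attacks only the terminal alkene, the chloroenone being electron-poor and the formyl group still masked as its acetal.

Step 25
Reactants: 36 aldehyde
Product: 37 α-(hydroxymethylene) lactam (enol form of the α-formyl lactam), used crude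
Conditions: TFA/H2O/CH2Cl2 (1:1:8), 0 °C
Reagents that add atoms: water O
Why: Cold aqueous acid hydrolyses the acetal to the formyl lactam, which rests as its conjugated enol; acetate and the secondary TBS ether should survive the short exposure.

Step 26
Reactants: 37 α-(hydroxymethylene) lactam
Product: 40 pentacyclic enal (rings A to E; ring-A cyclopentene carbaldehyde), via bridgehead formyl tricycle 38 (not isolated), via β-hydroxy aldehyde 39 (not isolated)
Conditions: Cs2CO3 (2.5 equiv), MeCN (0.005 M), 23 °C, then 60 °C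
Reagents that add atoms: none
Why: Carbonate ionises only the hydroxymethylene lactam (pKa about 12), whose α-carbon attacks the β-carbon of the tethered 3-chloroenone and expels chloride (addition–elimination, 6-endo-trig), closing ring C and with it the 3-azabicyclo[3.3.1]nonane. The aldehyde now sitting on the new bridgehead carbon is non-enolisable and is condensed with the enolate of the side-chain aldehyde (5-(enolexo)-exo-trig aldol, then E1cB loss of water), closing ring A. The closest known reaction types are C-alkenylation of 1,3-dicarbonyl anions by β-halo enones (vinylogous acylation) and the intramolecular aldol condensation of 1,6-dialdehydes to cyclopentene carbaldehydes. The new quaternary stereocenter can form only on the lactam face that carries the CH2 tether (1,3-cis bridging), so it is set by the existing ring-D stereocenter, and the pre-set allylic stereocenter of ring B is not involved. The step needs C- over O-alkenylation (O-attack would close an eight-membered ring), reaction of the lactam enolate before the aldehyde enolate (about five pKa units apart), and retention of the formyl group. The formyl group should be retained because after the first event it sits on a bridgehead carbon, so retro-Claisen loss would require an anti-Bredt enolate.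

Step 27
Reactants: 40 pentacyclic enal
Product: 42 ring-A α,β-unsaturated methyl ester, via carboxylic acid 41 (not isolated)
Conditions: NaClO2, NaH2PO4, 2-methyl-2-butene, t-BuOH/H2O, 0 °C; then Me3SiCHN2, MeOH/PhMe, 0 °C
Reagents that add atoms: sodium chlorite [Na+].[O-]Cl=O; trimethylsilyldiazomethane C[Si](C)(C)C=[N+]=[N-]
Why: Pinnick oxidation of the enal followed by diazoalkane esterification brings the carbon to the ester level without base, so the allylic ring-B center is not at risk.

Step 28
Reactants: 42 ring-A α,β-unsaturated methyl ester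
Product: 43 saturated methyl ester (TBS ether of the target)
Conditions: H2 (1 atm), 10% Pd/C, EtOAc, 0 to 23 °C
Reagents that add atoms: none
Why: Heterogeneous hydrogenation of the trisubstituted enoate should occur from the face syn to the lactam carbonyl, away from the quaternary carbon with its CH2OAc and ring-E arms, which places the new hydrogen cis to the neighbouring ring-fusion hydrogen, while the tetrasubstituted enone is left alone.

Step 29
Reactants: 43 saturated methyl ester
Product: 44 target CNP0123592.1
Conditions: HF·pyridine, pyridine, THF, 0 to 23 °C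
Reagents that add atoms: none
Why: Fluoride-mediated cleavage of the secondary TBS ether under mildly acidic conditions leaves the acetate, the methyl ester and the epimerisable centers untouched.

**Compound list**

1 | (S)-paraconic acid, (S)-5-oxotetrahydrofuran-3-carboxylic acid | O=C1C[C@H](C(=O)O)CO1 | starting material
2 | (R)-4-(hydroxymethyl)dihydrofuran-2(3H)-one | O=C1C[C@H](CO)CO1 | intermediate
3 | (R)-4-(benzyloxymethyl)dihydrofuran-2(3H)-one | O=C1C[C@H](COCc2ccccc2)CO1 | intermediate
4 | allyl bromide | C=CCBr | starting material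
5 | (3S,4R)-3-allyl-4-(benzyloxymethyl)dihydrofuran-2(3H)-one (trans) | C=CC[C@@H]1C(=O)OC[C@H]1COCc1ccccc1 | intermediate
6 | tert-butyl bromoacetate | CC(C)(C)OC(=O)CBr | starting material
7 | tert-butyl 2-[(3S,4R)-3-allyl-4-(benzyloxymethyl)-2-oxotetrahydrofuran-3-yl]acetate | C=CC[C@@]1(CC(=O)OC(C)(C)C)C(=O)OC[C@H]1COCc1ccccc1 | intermediate
8 | B-alkyl-9-BBN adduct of 7 (boron on the terminal carbon of the former allyl group) | C1CC2CCCC(C1)B2CCC[C@@]1(CC(=O)OC(C)(C)C)C(=O)OC[C@H]1COCc1ccccc1 | intermediate
9 | tert-butyl 2-[(3S,4R)-4-(benzyloxymethyl)-3-(3-hydroxypropyl)-2-oxotetrahydrofuran-3-yl]acetate | OCCC[C@@]1(CC(=O)OC(C)(C)C)C(=O)OC[C@H]1COCc1ccccc1 | intermediate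
10 | tert-butyl 2-[(3S,4R)-4-(benzyloxymethyl)-2-oxo-3-(3-oxopropyl)tetrahydrofuran-3-yl]acetate | O=CCC[C@@]1(CC(=O)OC(C)(C)C)C(=O)OC[C@H]1COCc1ccccc1 | intermediate
11 | (S)-4-benzyl-3-propionyloxazolidin-2-one | CCC(=O)N1[C@@H](Cc2ccccc2)COC1=O | starting material
12 | syn-aldol adduct of 10 and 11 (2S,3R in the new 3-hydroxy-2-methylacyl unit; two CH2 groups between the carbinol carbon and the lactone α-carbon) | O=C1OC[C@H](Cc2ccccc2)N1C(=O)[C@@H](C)[C@H](O)CC[C@@]1(CC(=O)OC(C)(C)C)C(=O)OC[C@H]1COCc1ccccc1 | intermediate
13 | TBS ether of 12 | O=C1OC[C@H](Cc2ccccc2)N1C(=O)[C@@H](C)[C@H](O[Si](C)(C)C(C)(C)C)CC[C@@]1(CC(=O)OC(C)(C)C)C(=O)OC[C@H]1COCc1ccccc1 | intermediate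
14 | primary alcohol from reductive removal of the auxiliary (HOCH2–CH(CH3)–CH(OTBS)–(CH2)2– chain on the lactone α-carbon) | OC[C@@H](C)[C@H](O[Si](C)(C)C(C)(C)C)CC[C@@]1(CC(=O)OC(C)(C)C)C(=O)OC[C@H]1COCc1ccccc1 | intermediate
15 | 2-nitrobenzenesulfonamide | NS(=O)(=O)c1ccccc1[N+](=O)[O-] | starting material
16 | N-alkyl 2-nitrobenzenesulfonamide from 14 | O=S(=O)(NC[C@@H](C)[C@H](O[Si](C)(C)C(C)(C)C)CC[C@@]1(CC(=O)OC(C)(C)C)C(=O)OC[C@H]1COCc1ccccc1)c1ccccc1[N+](=O)[O-] | intermediate
17 | diol from lactone reduction (two CH2OH groups, tert-butyl ester intact) | O=S(=O)(NC[C@@H](C)[C@H](O[Si](C)(C)C(C)(C)C)CC[C@@](CC(=O)OC(C)(C)C)(CO)[C@@H](CO)COCc1ccccc1)c1ccccc1[N+](=O)[O-] | intermediate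
18 | γ-lactone (4,4-disubstituted dihydrofuran-2(3H)-one) with free CH2OH arm, benzyloxymethyl arm and Ns-amide chain | O=S(=O)(NC[C@@H](C)[C@H](O[Si](C)(C)C(C)(C)C)CC[C@]1(CC(=O)OC1)[C@@H](CO)COCc1ccccc1)c1ccccc1[N+](=O)[O-] | intermediate
19 | N-Ns nine-membered cyclic amine (ring E) spiro-fused to the γ-lactone | O=S(=O)(c1ccccc1[N+](=O)[O-])N1C[C@@H](C)[C@H](O[Si](C)(C)C(C)(C)C)CC[C@]2(CC(=O)OC2)[C@H](COCc2ccccc2)C1 | intermediate
20 | free secondary amine of 19 | N1C[C@@H](C)[C@H](O[Si](C)(C)C(C)(C)C)CC[C@]2(CC(=O)OC2)[C@H](COCc2ccccc2)C1 | intermediate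
21 | bicyclic bridgehead lactam (rings D/E) with CH2OH on the quaternary carbon, CH2OBn on the adjacent CH, OTBS and CH3 on ring E | C1C(=O)N2C[C@@H](COCc3ccccc3)[C@]1(CO)CC[C@@H](O[Si](C)(C)C(C)(C)C)[C@H](C)C2 | intermediate
22 | triethylsilyl ether of 21 | C1C(=O)N2C[C@@H](COCc3ccccc3)[C@]1(CO[Si](CC)(CC)CC)CC[C@@H](O[Si](C)(C)C(C)(C)C)[C@H](C)C2 | intermediate
23 | α-(dimethoxymethyl) lactam (epimers at the lactam α-carbon) | COC(OC)C1C(=O)N2C[C@@H](COCc3ccccc3)[C@]1(CO[Si](CC)(CC)CC)CC[C@@H](O[Si](C)(C)C(C)(C)C)[C@H](C)C2 | intermediate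
24 | primary alcohol from 23 (triethylsilyl removed) | COC(OC)C1C(=O)N2C[C@@H](COCc3ccccc3)[C@]1(CO)CC[C@@H](O[Si](C)(C)C(C)(C)C)[C@H](C)C2 | intermediate
25 | neopentyl acetate | COC(OC)C1C(=O)N2C[C@@H](COCc3ccccc3)[C@]1(COC(C)=O)CC[C@@H](O[Si](C)(C)C(C)(C)C)[C@H](C)C2 | intermediate
26 | primary alcohol (benzyl removed) | COC(OC)C1C(=O)N2C[C@@H](CO)[C@]1(COC(C)=O)CC[C@@H](O[Si](C)(C)C(C)(C)C)[C@H](C)C2 | intermediate
27 | primary iodide | COC(OC)C1C(=O)N2C[C@@H](CI)[C@]1(COC(C)=O)CC[C@@H](O[Si](C)(C)C(C)(C)C)[C@H](C)C2 | intermediate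
28 | 3-ethoxycyclohex-2-en-1-one | CCOC1=CC(=O)CCC1 | starting material
29 | allyl chloroformate | C=CCOC(=O)Cl | starting material
30 | allyl (5-ethoxycyclohexa-1,5-dien-1-yl) carbonate | C=CCOC(=O)OC1=CCCC(OCC)=C1 | intermediate
31 | (R)-6-allyl-3-ethoxycyclohex-2-en-1-one | CCOC1=CC(=O)[C@@H](CC=C)CC1 | intermediate
32 | (R)-6-allyl-3-ethoxy-2-iodocyclohex-2-en-1-one | CCOC1=C(I)C(=O)[C@@H](CC=C)CC1 | intermediate
33 | (R)-4-allyl-3-chloro-2-iodocyclohex-2-en-1-one | IC1=C(Cl)[C@@H](CC=C)CCC1=O | intermediate
34 | alkylzinc iodide from 27 | COC(OC)C1C(=O)N2C[C@@H](C[Zn]I)[C@]1(COC(C)=O)CC[C@@H](O[Si](C)(C)C(C)(C)C)[C@H](C)C2 | intermediate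
35 | coupled product: lactam CH2 attached to the α-carbon of the 4-allyl-3-chlorocyclohexenone | COC(OC)C1C(=O)N2C[C@@H](CC3=C(Cl)[C@@H](CC=C)CCC3=O)[C@]1(COC(C)=O)CC[C@@H](O[Si](C)(C)C(C)(C)C)[C@H](C)C2 | intermediate
36 | aldehyde (CH2CHO arm on ring B) | COC(OC)C1C(=O)N2C[C@@H](CC3=C(Cl)[C@@H](CC=O)CCC3=O)[C@]1(COC(C)=O)CC[C@@H](O[Si](C)(C)C(C)(C)C)[C@H](C)C2 | intermediate
37 | α-(hydroxymethylene) lactam, enol form of the α-formyl lactam | OC=C1C(=O)N2C[C@@H](CC3=C(Cl)[C@@H](CC=O)CCC3=O)[C@]1(COC(C)=O)CC[C@@H](O[Si](C)(C)C(C)(C)C)[C@H](C)C2 | intermediate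
38 | bridgehead formyl tricycle (ring C closed, quaternary carbon set, both aldehydes free) | O=C[C@@]12C(=O)N3C[C@@H](CC4=C1[C@@H](CC=O)CCC4=O)[C@]2(COC(C)=O)CC[C@@H](O[Si](C)(C)C(C)(C)C)[C@H](C)C3 | intermediate
39 | β-hydroxy aldehyde (ring A closed; carbinol and formyl-bearing centers undefined) | O=CC1C(O)[C@@]23C(=O)N4C[C@@H](CC5=C2[C@@H]1CCC5=O)[C@]3(COC(C)=O)CC[C@@H](O[Si](C)(C)C(C)(C)C)[C@H](C)C4 | intermediate
40 | pentacyclic enal (ring-A cyclopentene carbaldehyde) | O=CC1=C[C@@]23C(=O)N4C[C@@H](CC5=C2[C@@H]1CCC5=O)[C@]3(COC(C)=O)CC[C@@H](O[Si](C)(C)C(C)(C)C)[C@H](C)C4 | intermediate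
41 | ring-A α,β-unsaturated carboxylic acid | OC(=O)C1=C[C@@]23C(=O)N4C[C@@H](CC5=C2[C@@H]1CCC5=O)[C@]3(COC(C)=O)CC[C@@H](O[Si](C)(C)C(C)(C)C)[C@H](C)C4 | intermediate
42 | ring-A α,β-unsaturated methyl ester | COC(=O)C1=C[C@@]23C(=O)N4C[C@@H](CC5=C2[C@@H]1CCC5=O)[C@]3(COC(C)=O)CC[C@@H](O[Si](C)(C)C(C)(C)C)[C@H](C)C4 | intermediate
43 | TBS ether of the target | COC(=O)[C@@H]1C[C@@]23C(=O)N4C[C@@H](CC5=C2[C@@H]1CCC5=O)[C@]3(COC(C)=O)CC[C@@H](O[Si](C)(C)C(C)(C)C)[C@H](C)C4 | intermediate
44 | CNP0123592.1 | COC(=O)[C@@H]1C[C@@]23C(=O)N4C[C@@H](CC5=C2[C@@H]1CCC5=O)[C@]3(COC(C)=O)CC[C@@H](O)[C@H](C)C4 | target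

**Step count and risks**

Total step count: 29. Longest linear sequence: 25 steps (steps 1 to 18, then 23 to 29); the ring-B branch is steps 19 to 22.

Steps most likely to fail:

Step 26. The hindered lactam α-carbon may fail to attack the fully substituted enone β-carbon. Then O-cyclisation of the side-chain aldehyde enol onto the chloroenone (furan formation), intermolecular condensation, or epimerisation of the allylic ring-B center may take over. Fallback, from 35 back to 40: the two bond formations are separated. The acetal of 35 is hydrolysed first (TFA/H2O, 0 °C) to the hydroxymethylene lactam that still carries the allyl group F1. The lactam α-carbon is then joined to the chloroenone carbon by intramolecular α-alkenylation of the 1,3-dicarbonyl under zerovalent palladium catalysis (Pd(PPh3)4, K3PO4, THF, 60 °C), which should give the tricyclic bridgehead aldehyde with intact allyl group F2. Lemieux–Johnson cleavage of the allyl group gives dialdehyde 38, now isolated, and dibenzylammonium trifluoroacetate in benzene at 50 °C effects the aldol condensation to 40.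

Step 12. Intermolecular Mitsunobu alkylation (oligomerisation) may outrun closure of the nine-membered ring at the β-branched carbinol. Fallback, from 14 back to 19: the ring is closed through the other C–N bond, at the unhindered carbinol. Alcohol 14 is protected with 4-methoxybenzyl trichloroacetimidate and CSA as the PMB ether F3. LiBH4 reduction gives the diol F4, which CSA lactonises to the γ-lactone with free CH2OH arm F5. Intermolecular Mitsunobu reaction with 15, which can be driven with excess reagents, gives the Ns-amide on the hindered arm F6. DDQ removes the PMB group to give the primary alcohol F7, and high-dilution Mitsunobu closure at this unbranched CH2OH gives 19.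

Step 22. Chloride may enter at the wrong terminus (loss of regiocontrol), or HCl may cause epimerisation or addition at the allyl-bearing center. Fallback, from 31 back to 40: the vinylogous acyl chloride is dispensed with. Compound 31 is reduced with iBu2AlH and the carbinol hydrolysed with aqueous HCl (Stork–Danheiser transposition) to (R)-4-allylcyclohex-2-en-1-one F8. Iodination with I2 and pyridine gives (R)-4-allyl-2-iodocyclohex-2-en-1-one F9. Negishi coupling with 34 gives the chlorine-free coupled enone F10, Lemieux–Johnson cleavage the aldehyde F11, and acetal hydrolysis the hydroxymethylene lactam F12. Cs2CO3 then triggers intramolecular Michael addition of the lactam α-carbon to the enone β-carbon followed by the same aldol condensation, giving the saturated ketone enal F13. Its more substituted trimethylsilyl enol ether F14 (Me3SiCl, NaI, Et3N, MeCN) is dehydrogenated with Pd(OAc)2 in MeCN (Saegusa–Ito oxidation) to enone 40.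

**Further compounds**

F1 | step 26 | α-(hydroxymethylene) lactam with allyl group and chloroenone | OC=C1C(=O)N2C[C@@H](CC3=C(Cl)[C@@H](CC=C)CCC3=O)[C@]1(COC(C)=O)CC[C@@H](O[Si](C)(C)C(C)(C)C)[C@H](C)C2
F2 | step 26 | tricyclic bridgehead aldehyde with intact allyl group | O=C[C@@]12C(=O)N3C[C@@H](CC4=C1[C@@H](CC=C)CCC4=O)[C@]2(COC(C)=O)CC[C@@H](O[Si](C)(C)C(C)(C)C)[C@H](C)C3
F3 | step 12 | PMB ether of 14 | COc1ccc(COC[C@@H](C)[C@H](O[Si](C)(C)C(C)(C)C)CC[C@@]2(CC(=O)OC(C)(C)C)C(=O)OC[C@H]2COCc2ccccc2)cc1
F4 | step 12 | diol from lactone reduction of F3 | COc1ccc(COC[C@@H](C)[C@H](O[Si](C)(C)C(C)(C)C)CC[C@@](CC(=O)OC(C)(C)C)(CO)[C@@H](CO)COCc2ccccc2)cc1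
F5 | step 12 | γ-lactone with free CH2OH arm and PMB-protected chain | COc1ccc(COC[C@@H](C)[C@H](O[Si](C)(C)C(C)(C)C)CC[C@]2(CC(=O)OC2)[C@@H](CO)COCc2ccccc2)cc1
F6 | step 12 | Ns-amide on the hindered CH2 arm, PMB-protected chain | COc1ccc(COC[C@@H](C)[C@H](O[Si](C)(C)C(C)(C)C)CC[C@]2(CC(=O)OC2)[C@@H](CNS(=O)(=O)c2ccccc2[N+](=O)[O-])COCc2ccccc2)cc1
F7 | step 12 | Ns-amide with free primary alcohol at the chain end | OC[C@@H](C)[C@H](O[Si](C)(C)C(C)(C)C)CC[C@]1(CC(=O)OC1)[C@@H](CNS(=O)(=O)c1ccccc1[N+](=O)[O-])COCc1ccccc1
F8 | step 22 | (R)-4-allylcyclohex-2-en-1-one | O=C1C=C[C@@H](CC=C)CC1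
F9 | step 22 | (R)-4-allyl-2-iodocyclohex-2-en-1-one | O=C1C(I)=C[C@@H](CC=C)CC1
F10 | step 22 | chlorine-free coupled enone | COC(OC)C1C(=O)N2C[C@@H](CC3=C[C@@H](CC=C)CCC3=O)[C@]1(COC(C)=O)CC[C@@H](O[Si](C)(C)C(C)(C)C)[C@H](C)C2
F11 | step 22 | chlorine-free aldehyde | COC(OC)C1C(=O)N2C[C@@H](CC3=C[C@@H](CC=O)CCC3=O)[C@]1(COC(C)=O)CC[C@@H](O[Si](C)(C)C(C)(C)C)[C@H](C)C2
F12 | step 22 | chlorine-free α-(hydroxymethylene) lactam | OC=C1C(=O)N2C[C@@H](CC3=C[C@@H](CC=O)CCC3=O)[C@]1(COC(C)=O)CC[C@@H](O[Si](C)(C)C(C)(C)C)[C@H](C)C2
F13 | step 22 | saturated ketone enal (two ring-B CH centers next to the ketone side undefined) | O=CC1=C[C@@]23C(=O)N4C[C@@H](CC5C2[C@@H]1CCC5=O)[C@]3(COC(C)=O)CC[C@@H](O[Si](C)(C)C(C)(C)C)[C@H](C)C4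
F14 | step 22 | trimethylsilyl enol ether of F13 (more substituted side) | O=CC1=C[C@@]23C(=O)N4C[C@@H](CC=5C2[C@@H]1CCC5O[Si](C)(C)C)[C@]3(COC(C)=O)CC[C@@H](O[Si](C)(C)C(C)(C)C)[C@H](C)C4
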